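**Plan**
- Retrosynthesis: cut the two resorcinol C–C(=O) bonds (double acylation by a diacid), then the ring A O–CH3 bond, then ring A itself at C4–C5 and C1–C2. This leaves an acetonyl ether on the ring B catechol oxygen and methyl 4-oxohex-5-enoate.
- Enabling feature: ring A carries OMe (C3) and the bridging oxygen (C4) on adjacent carbons, with the chain at C1 para to the bridge. C2–C3–C4 therefore map onto an aryloxyacetone and C5–C6–C1 onto an alkyl vinyl ketone.
- Forward: ring B is bought with its two oxygens differentiated; its chain is installed (olefination, alkene hydrogenation) and the free 3-OH is acetonylated. Ring A is then annulated and aromatised on that oxygen; methylation, debenzylation and saponification follow, and the two resorcinol rings are attached last.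
- Stereochemistry: the target has none; the racemic centres of the annulation intermediates vanish on aromatisation.

Key step: step 5

Remark: the target has no stereocentre and no stereogenic double bond, so "single enantiomer" is taken to mean the achiral constitution as drawn.

**Step 1**
Reactants: 1 4-(benzyloxy)-3-hydroxybenzaldehyde; 2 methyl (triphenylphosphoranylidene)acetate
Product: 3 methyl (2E)-3-[4-(benzyloxy)-3-hydroxyphenyl]prop-2-enoate
Conditions: 2 (1.15 equiv), toluene, 90 °C
Reagents that add atoms: none
Why: Wittig olefination with a stabilised ylide needs no added base, tolerates the free phenol and should give the E-cinnamate.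

**Step 2**
Reactants: 3 methyl (2E)-3-[4-(benzyloxy)-3-hydroxyphenyl]prop-2-enoate
Product: 4 methyl 3-[4-(benzyloxy)-3-hydroxyphenyl]propanoate
Conditions: H2 (4 atm), RhCl(PPh3)3 (3 mol %), toluene/MeOH 1:1, 50 °C
Reagents that add atoms: none
Why: Homogeneous Rh(I)-catalysed hydrogenation saturates the conjugated disubstituted alkene but does not hydrogenolyse the aryl benzyl ether, which heterogeneous Pd would cleave.

**Step 3**
Reactants: 4 methyl 3-[4-(benzyloxy)-3-hydroxyphenyl]propanoate; 5 chloroacetone
Product: 6 methyl 3-[4-(benzyloxy)-3-(2-oxopropoxy)phenyl]propanoate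
Conditions: 5 (1.3 equiv), K2CO3 (1.5 equiv), KI (10 mol %), acetone, reflux
Reagents that add atoms: none
Why: Williamson etherification of the only free phenol with an α-halo ketone (Finkelstein-assisted SN2); the methyl ester is inert to K2CO3 in acetone.

**Step 4**
Reactants: 7 methyl 4-chloro-4-oxobutanoate; 8 tributyl(vinyl)stannane
Product: 9 methyl 4-oxohex-5-enoate
Conditions: PdCl2(PPh3)2 (1 mol %), THF, 50 °C; bulb-to-bulb distillation over BHT, stored cold
Reagents that add atoms: none
Why: Stille acylation of an acid chloride with a vinylstannane gives the vinyl ketone under neutral conditions that spare the methyl ester and exclude over-addition.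

**Step 5**
Reactants: 6 methyl 3-[4-(benzyloxy)-3-(2-oxopropoxy)phenyl]propanoate; 9 methyl 4-oxohex-5-enoate
Product: 12 methyl 3-[4-(benzyloxy)-3-[2-hydroxy-4-(3-methoxy-3-oxopropyl)phenoxy]phenyl]propanoate, via diketone Michael adduct 10 (not isolated), via aryloxycyclohexenone 11 (not isolated)
Conditions: 9 (1.2 equiv, slow addition), NaOMe (0.3 equiv), MeOH, 0 °C to rt, then 60 °C; TsOH·H2O (0.5 equiv), solvent switch to DMSO; Pd(TFA)2 (5 mol %), 2-(dimethylamino)pyridine (10 mol %), O2 (1 atm), 80 °C
Reagents that add atoms: none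
Why: Catalytic methoxide equilibrates the enolates of 6, and the one at the aryloxy-bearing carbon, expected to be about three pKa units more acidic than the methyl group, adds to the unsubstituted terminus of 9 (C4–C5 bond) to give diketone 10. The methyl enolate of 10 then attacks the unhindered chain ketone in a 6-(enolexo)-exo-trig aldol addition (C1–C2 bond) and E1cB loss of water gives enone 11, the whole being a Robinson annulation of an α-oxygenated methyl ketone with an alkyl vinyl ketone. The alternative closure of the chain α′-methylene onto the acetyl carbonyl should be slower under alkoxide catalysis because that carbonyl is flanked by the branched aryloxy-bearing carbon; secondary-amine catalysis is avoided because it would activate that carbonyl as an iminium ion. Pd(II)-catalysed aerobic dehydrogenation (Pd enolate, β-hydride elimination, tautomerisation) then converts 11 into phenol 12 without touching the benzyl ether or the esters. The stereocentre created at the aryloxy carbon is racemic and is erased on aromatisation, so no stereocontrol is required. Connectivity fixes the pattern: the former ketone carbon becomes the C–OH next to the diaryl ether carbon and the ester chain sits para to the ether oxygen.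

**Step 6**
Reactants: 12 methyl 3-[4-(benzyloxy)-3-[2-hydroxy-4-(3-methoxy-3-oxopropyl)phenoxy]phenyl]propanoate
Product: 13 methyl 3-[4-(benzyloxy)-3-[2-methoxy-4-(3-methoxy-3-oxopropyl)phenoxy]phenyl]propanoate
Conditions: MeI (2 equiv), K2CO3 (2 equiv), acetone, 50 °C
Reagents that add atoms: iodomethane, CI
Why: Williamson O-methylation of the single free phenol; the conditions leave esters and benzyl ether intact and would re-esterify any acid formed by adventitious hydrolysis in step 5.

**Step 7**
Reactants: 13 methyl 3-[4-(benzyloxy)-3-[2-methoxy-4-(3-methoxy-3-oxopropyl)phenoxy]phenyl]propanoate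
Product: 14 methyl 3-[4-hydroxy-3-[2-methoxy-4-(3-methoxy-3-oxopropyl)phenoxy]phenyl]propanoate
Conditions: H2 (1 atm), 10% Pd/C, EtOAc/MeOH, rt
Reagents that add atoms: none
Why: Catalytic hydrogenolysis cleaves the aryl benzyl ether selectively; the diaryl ether, aryl methyl ether and esters are inert.

**Step 8**
Reactants: 14 methyl 3-[4-hydroxy-3-[2-methoxy-4-(3-methoxy-3-oxopropyl)phenoxy]phenyl]propanoate
Product: 15 3-[3-[4-(2-carboxyethyl)-2-methoxyphenoxy]-4-hydroxyphenyl]propanoic acid
Conditions: LiOH·H2O (5 equiv), degassed THF/MeOH/H2O, rt; then 1 M HCl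
Reagents that add atoms: lithium hydroxide, [Li+].[OH-]
Why: Saponification (BAc2) of both unhindered methyl esters; the ethers are base-stable and degassing protects the phenoxide from air.

**Step 9**
Reactants: 15 3-[3-[4-(2-carboxyethyl)-2-methoxyphenoxy]-4-hydroxyphenyl]propanoic acid; 16 resorcinol
Product: 17 verbenachalcone, 1-(2,4-dihydroxyphenyl)-3-[3-[4-[3-(2,4-dihydroxyphenyl)-3-oxopropyl]-2-methoxyphenoxy]-4-hydroxyphenyl]propan-1-one
Conditions: 16 (6 equiv), BF3·OEt2 (neat, as solvent), 85 °C; then aq. NaOAc, 50 °C (cleaves boron chelates)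
Reagents that add atoms: none
Why: Friedel–Crafts (Nencki-type) C-acylation of resorcinol by the BF3-activated carboxylic acids should occur at C4, ortho to one hydroxyl and para to the other, giving the chelated 2,4-dihydroxyphenyl ketones, while excess resorcinol outcompetes intramolecular indanone formation.

**Compound list**
1 | 4-(benzyloxy)-3-hydroxybenzaldehyde | O=Cc1ccc(OCc2ccccc2)c(O)c1 | starting material
2 | methyl (triphenylphosphoranylidene)acetate | COC(=O)C=P(c1ccccc1)(c1ccccc1)c1ccccc1 | starting material
3 | methyl (2E)-3-[4-(benzyloxy)-3-hydroxyphenyl]prop-2-enoate | COC(=O)/C=C/c1ccc(OCc2ccccc2)c(O)c1 | intermediate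
4 | methyl 3-[4-(benzyloxy)-3-hydroxyphenyl]propanoate | COC(=O)CCc1ccc(OCc2ccccc2)c(O)c1 | intermediate
5 | chloroacetone | CC(=O)CCl | starting material
6 | methyl 3-[4-(benzyloxy)-3-(2-oxopropoxy)phenyl]propanoate | COC(=O)CCc1ccc(OCc2ccccc2)c(OCC(C)=O)c1 | intermediate
7 | methyl 4-chloro-4-oxobutanoate | COC(=O)CCC(=O)Cl | starting material
8 | tributyl(vinyl)stannane | C=C[Sn](CCCC)(CCCC)CCCC | starting material
9 | methyl 4-oxohex-5-enoate | COC(=O)CCC(=O)C=C | intermediate
10 | methyl 7-[2-(benzyloxy)-5-(3-methoxy-3-oxopropyl)phenoxy]-4,8-dioxononanoate (racemic) | COC(=O)CCC(=O)CCC(Oc1cc(CCC(=O)OC)ccc1OCc1ccccc1)C(C)=O | intermediate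
11 | methyl 3-[4-(benzyloxy)-3-{[4-(3-methoxy-3-oxopropyl)-2-oxocyclohex-3-en-1-yl]oxy}phenyl]propanoate (racemic) | COC(=O)CCC1=CC(=O)C(Oc2cc(CCC(=O)OC)ccc2OCc2ccccc2)CC1 | intermediate
12 | methyl 3-[4-(benzyloxy)-3-[2-hydroxy-4-(3-methoxy-3-oxopropyl)phenoxy]phenyl]propanoate | COC(=O)CCc1ccc(OCc2ccccc2)c(Oc2ccc(CCC(=O)OC)cc2O)c1 | intermediate
13 | methyl 3-[4-(benzyloxy)-3-[2-methoxy-4-(3-methoxy-3-oxopropyl)phenoxy]phenyl]propanoate | COC(=O)CCc1ccc(OCc2ccccc2)c(Oc2ccc(CCC(=O)OC)cc2OC)c1 | intermediate
14 | methyl 3-[4-hydroxy-3-[2-methoxy-4-(3-methoxy-3-oxopropyl)phenoxy]phenyl]propanoate | COC(=O)CCc1ccc(O)c(Oc2ccc(CCC(=O)OC)cc2OC)c1 | intermediate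
15 | 3-[3-[4-(2-carboxyethyl)-2-methoxyphenoxy]-4-hydroxyphenyl]propanoic acid | OC(=O)CCc1ccc(O)c(Oc2ccc(CCC(O)=O)cc2OC)c1 | intermediate
16 | resorcinol | Oc1cccc(O)c1 | starting material
17 | verbenachalcone | COc1cc(CCC(=O)c2ccc(O)cc2O)ccc1Oc1cc(CCC(=O)c2ccc(O)cc2O)ccc1O | target

**Step count and risks**
Total steps: 9. Longest linear sequence: 8 steps (1 → 3 → 4 → 6 → 12 → 13 → 14 → 15 → 17); step 4 is the side branch.

Risk 1, step 5. Michael addition could occur at the methyl carbon or twice at the aryloxy carbon. The aldol closure could run from the chain α′-methylene onto the acetyl carbonyl, and the dehydrogenation could stall or degrade the α-aryloxy ketone. The fallback gives up the de novo ring synthesis and joins two preformed arenes. It sets out from phenol 4 and returns at 13. Commercial 4-bromo-3-methoxybenzaldehyde is olefinated with ylide 2 to methyl (2E)-3-(4-bromo-3-methoxyphenyl)prop-2-enoate F1. Hydrogenation over RhCl(PPh3)3, which keeps the aryl bromide, gives methyl 3-(4-bromo-3-methoxyphenyl)propanoate F2. Ullmann diaryl ether coupling of F2 with 4 (CuI, N,N-dimethylglycine, Cs2CO3, dioxane, 100 °C) should give 13 directly.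

Risk 2, step 9. Incomplete double acylation, indanone closure of the activated 3-arylpropanoic acids, or ether cleavage in hot Lewis acid could erode the last step. The fallback replaces electrophilic acylation by addition of a defined aryl nucleophile. It sets out from 13 and returns at 17. Diester 13 is converted with MeNHOMe·HCl/iPrMgCl (THF, −20 °C) into 3-[4-(benzyloxy)-3-[2-methoxy-4-[3-[methoxy(methyl)amino]-3-oxopropyl]phenoxy]phenyl]-N-methoxy-N-methylpropanamide F3. 4-Bromoresorcinol is benzylated (BnBr, K2CO3) to 2,4-bis(benzyloxy)-1-bromobenzene F4, and bromine–lithium exchange (n-BuLi, THF, −78 °C) gives [2,4-bis(benzyloxy)phenyl]lithium F5. Addition of F5 (2.5 equiv) to F3 gives 1-[2,4-bis(benzyloxy)phenyl]-3-[4-(benzyloxy)-3-[4-[3-[2,4-bis(benzyloxy)phenyl]-3-oxopropyl]-2-methoxyphenoxy]phenyl]propan-1-one F6. Global hydrogenolysis (H2, Pd/C, EtOAc/THF, rt) then gives 17.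

Risk 3, step 4. The vinyl ketone may polymerise during isolation or carry tin residues into the base-catalysed annulation. The fallback generates it in the annulation flask from a stable precursor. It sets out from 7 and returns at 9, formed in situ in step 5. Friedel–Crafts acylation of ethylene with 7 (AlCl3, CH2Cl2, 0 °C) gives methyl 6-chloro-4-oxohexanoate F7. F7 is added to 6 with one extra equivalent of NaOMe, so that E1cB loss of HCl releases 9 at low stationary concentration.

**Further compounds**
F1 | step 5 | methyl (2E)-3-(4-bromo-3-methoxyphenyl)prop-2-enoate | COC(=O)/C=C/c1ccc(Br)c(OC)c1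
F2 | step 5 | methyl 3-(4-bromo-3-methoxyphenyl)propanoate | COC(=O)CCc1ccc(Br)c(OC)c1
F3 | step 9 | 3-[4-(benzyloxy)-3-[2-methoxy-4-[3-[methoxy(methyl)amino]-3-oxopropyl]phenoxy]phenyl]-N-methoxy-N-methylpropanamide | CON(C)C(=O)CCc1ccc(OCc2ccccc2)c(Oc2ccc(CCC(=O)N(C)OC)cc2OC)c1
F4 | step 9 | 2,4-bis(benzyloxy)-1-bromobenzene | Brc1ccc(OCc2ccccc2)cc1OCc1ccccc1
F5 | step 9 | [2,4-bis(benzyloxy)phenyl]lithium | [Li]c1ccc(OCc2ccccc2)cc1OCc1ccccc1
F6 | step 9 | 1-[2,4-bis(benzyloxy)phenyl]-3-[4-(benzyloxy)-3-[4-[3-[2,4-bis(benzyloxy)phenyl]-3-oxopropyl]-2-methoxyphenoxy]phenyl]propan-1-one | COc1cc(CCC(=O)c2ccc(OCc3ccccc3)cc2OCc2ccccc2)ccc1Oc1cc(CCC(=O)c2ccc(OCc3ccccc3)cc2OCc2ccccc2)ccc1OCc1ccccc1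
F7 | step 4 | methyl 6-chloro-4-oxohexanoate | COC(=O)CCC(=O)CCCl
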